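Saturday's flask cannot have made its target by one pass of each enzyme: at 4.00 h it reads 35 %, which is c(target) = 0.0175 M, far more than its charged c(free enzyme) = 25 µM. So I count passes.

common to all: starting material 0.050 M; free enzyme 25 µM

| charge | second substrate | remark | time |
|---|---|---|---|
| Saturday's | 0.040 M | the very flask that is asked about, followed so far |  |
| flask | 0.0400 M |  | 5.0 h |

Saturday's run (percent of the starting material charged)

| time / h | target / % | starting material / % |
|---|---|---|
| 0.333 | 8 | 92 |
| 0.667 | 16 | 84 |
| 1.50 | 26 | 72 |
| 4.00 | 35 | 66 |

(each reading ± 1.5 percentage points)

- gamma: at 5.0 h add second substrate, 50.0 % of the amount charged, then wait 10 h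
- theta: change nothing and wait 10 h more
- zeta: at 5.0 h take out 90 % of the target then present, then wait 10 h
- alpha: at 5.0 h add free enzyme, 50.0 % of the amount charged, then wait 10 h

- removed target is counted in
- the numbers in the tables scatter with a standard deviation of 1.5 percentage points
- additions bring no volume worth counting

* target, in percent of the starting material first charged, at 5.0 h
* the option that brings most further target ("none" if no option brings more than 2 percentage points) (gamma / theta / zeta / alpha / none)
* target present, with what was taken out counted in, in percent of the starting material first charged, after zeta
* target present, with what was taken out counted in, in percent of the starting material first charged, after alpha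

Saturday's flask is the flask asked about, and its budget, read at 4.00 h with the scatter of that reading, is 700, the target made per enzyme charged (the usual term is turnover number). In powers of ten the budget is 2.85, and the starting material stands 3.30 powers above the enzyme. The target thus stands 0.456 powers below the charge of starting material, which is the reading of 35 % told again. The first 0.333 h brings 8 %, but the stretch from 1.50 h to 4.00 h brings 9 percentage points, with 66 % of the starting material still there. I read this as an enzyme dying, though these readings cannot exclude a balance.

The neighbour flask looks nearly the same and differs in one charge, 0.12 M of starting material. If its budget is the same, it makes the same c(target), but that is divided by a charge 2.40 times as large. The difference grows to 0.836 powers, so I expect 14.6 % there. By my own reckoning, the same budget on the 12.5 µM of free enzyme added in alpha adds 18 points.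

The forecast gives 36.5 % now, names alpha as best, and gives 38 % after zeta and 54 % after alpha, with the words “I lean to enzyme death”.

The flask gives 37.2 % at 5.0 h, with alpha best, 38.1 % after zeta and 44.1 % after alpha.

    free enzyme → spent catalyst (k = 0.0360 min⁻¹)
    second complex → free enzyme + target (k = 33.0 min⁻¹)
    first complex ⇌ loaded enzyme + first product (K = 0.0510 M, k = 220 min⁻¹)
    second substrate + loaded enzyme ⇌ second complex (K = 13.0 M⁻¹, k = 19000 M⁻¹ min⁻¹)
    starting material + free enzyme ⇌ first complex (K = 16.0 M⁻¹, k = 62000 M⁻¹ min⁻¹)

Alpha gains 6.9 points, which is 276 turnovers per added enzyme, fewer than Saturday's budget, in a flask holding 0.0186 M of first product at 5.00 h. This flask's own budget at 5.0 h is 743. The neighbour gives 21.4 %, more than my expected share, a budget of 1030, with 74.8 % of its catalyst spent at 5.00 h.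

All runs are simulated from invented constants; scatter was added.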